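**Plan**

- Retrosynthetic cuts, in order: (a) the CH2–C(CH3)2 bond of ring A (the 4-bromo-3,3-dimethylcyclohexylidene ring), giving a tertiary β-bromo trifluoroacetate and an allylsilane; (b) the bond from hydrindane C-1 to the silyl-bearing carbon (Claisen); (c) C-1–C-2 of the cyclopentane (Dieckmann); (d) C-3a–C-7a of the cyclohexane (bromonium-type tertiary cation plus silyl enol ether).
- Forward order: cyclohexane of the hydrindane (step 8), cyclopentanone (step 11), side chain by Mitsunobu/Claisen (step 14), ring A last (step 19).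
- Enabling feature: in ring A the C(CH3)2 carbon has a vicinal C–Br, so it is a latent bromonium-stabilised tertiary cation. The ring CH2 next to it is allylic to the exocyclic alkene, so it is the γ-terminus of an allylsilane whose β-carbon is the alkylidene ring carbon; loss of silicon forms the alkene.
- Stereochemistry: both C–Br centres come from Sharpless and Shi epoxides opened by bromide with inversion and are kept by bromine participation. C-3a/C-7a come from chair closure of a (Z)-silyl enol ether, C-7 from equatorial MeMgBr addition, C-1/C-2 from epimerisation and hydride attack anti to the side chain. The alkene geometry is relayed by anti-SE2' from the Claisen-made C–Si centre.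

Key step: step 19

Remark: hydrindane atoms are numbered as in indene (C-1, C-2, C-3, C-3a, C-4 … C-7a); 1, 6, 9 (as its hydrate), 20 and 21 are taken as commercial.
Remark: the D-fructose-derived Shi ketone is assumed to give the (R)-epoxide from a 2-methylalk-2-ene terminus; if the sense were opposite, its enantiomer would be used.

**Step 1**
Reactants: 1 tert-butyl(but-3-yn-1-yloxy)dimethylsilane
Product: 3 (2E)-5-{[tert-butyl(dimethyl)silyl]oxy}-3-methylpent-2-en-1-ol, via alkenylalane 2 (not isolated)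
Conditions: Me3Al, Cp2ZrCl2 (20 mol %), CH2Cl2, 0 °C to rt; then n-BuLi, (CH2O)n, THF, −78 °C to rt
Reagents that add atoms: trimethylaluminium C[Al](C)C; formaldehyde (as paraformaldehyde) C=O
Why: Zirconium-catalysed carboalumination (Negishi) adds Me and Al syn across the terminal alkyne with the metal at the terminus, and hydroxymethylation of the derived alanate with retention should give the (E)-trisubstituted allylic alcohol.

**Step 2**
Reactants: 3 (2E)-5-{[tert-butyl(dimethyl)silyl]oxy}-3-methylpent-2-en-1-ol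
Product: 4 [(2R,3R)-3-(2-{[tert-butyl(dimethyl)silyl]oxy}ethyl)-3-methyloxiran-2-yl]methanol
Conditions: Ti(O-i-Pr)4 (10 mol %), D-(−)-diethyl tartrate (12 mol %), t-BuOOH, 4 Å MS, CH2Cl2, −20 °C
Reagents that add atoms: tert-butyl hydroperoxide CC(C)(C)OO
Why: Sharpless asymmetric epoxidation of the (E)-allylic alcohol with the D-tartrate should deliver the (2R,3R)-epoxide, which fixes the later C-3a centre and, after inversion, C-4.

**Step 3**
Reactants: 4 [(2R,3R)-3-(2-{[tert-butyl(dimethyl)silyl]oxy}ethyl)-3-methyloxiran-2-yl]methanol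
Product: 5 tert-butyl{2-[(2R,3S)-3-(iodomethyl)-2-methyloxiran-2-yl]ethoxy}dimethylsilane
Conditions: I2, PPh3, imidazole, CH2Cl2, 0 °C
Reagents that add atoms: iodine II
Why: Appel-type iodination of the primary alcohol should leave the epoxide untouched (the descriptor change is only a priority change).

**Step 4**
Reactants: 5 tert-butyl{2-[(2R,3S)-3-(iodomethyl)-2-methyloxiran-2-yl]ethoxy}dimethylsilane; 6 dimethyl (2-oxopropyl)phosphonate
Product: 8 dimethyl {4-[(2R,3R)-3-(2-{[tert-butyl(dimethyl)silyl]oxy}ethyl)-3-methyloxiran-2-yl]-2-oxobutyl}phosphonate, via phosphonate dianion 7 (not isolated)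
Conditions: 6, NaH, THF, 0 °C; n-BuLi, 0 °C; then 5, −20 °C to rt
Reagents that add atoms: none
Why: γ-Alkylation of a β-keto phosphonate dianion takes place at the more reactive terminal carbanion, and SN2 at the primary iodide should be faster than epoxide opening.

**Step 5**
Reactants: 8 dimethyl {4-[(2R,3R)-3-(2-{[tert-butyl(dimethyl)silyl]oxy}ethyl)-3-methyloxiran-2-yl]-2-oxobutyl}phosphonate; 9 prop-2-en-1-yl oxoacetate (allyl glyoxylate)
Product: 10 prop-2-en-1-yl (2E)-6-[(2R,3R)-3-(2-{[tert-butyl(dimethyl)silyl]oxy}ethyl)-3-methyloxiran-2-yl]-4-oxohex-2-enoate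
Conditions: LiCl, i-Pr2NEt, MeCN, 0 °C to rt
Reagents that add atoms: none
Why: Horner–Wadsworth–Emmons olefination under mild Masamune–Roush conditions should give the (E)-4-oxo-enoate without opening the epoxide.

**Step 6**
Reactants: 10 prop-2-en-1-yl (2E)-6-[(2R,3R)-3-(2-{[tert-butyl(dimethyl)silyl]oxy}ethyl)-3-methyloxiran-2-yl]-4-oxohex-2-enoate
Product: 11 prop-2-en-1-yl (2E,7S,8R)-7-bromo-10-{[tert-butyl(dimethyl)silyl]oxy}-8-hydroxy-8-methyl-4-oxodec-2-enoate
Conditions: Li2NiBr4, THF, 0 °C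
Reagents that add atoms: Li2NiBr4 [Li+].[Li+].[Ni+2].[Br-].[Br-].[Br-].[Br-]
Why: Soft bromide opens the trisubstituted epoxide by SN2 at the secondary carbon with inversion, which sets the (S)-C–Br centre next to the tertiary alcohol.

**Step 7**
Reactants: 11 prop-2-en-1-yl (2E,7S,8R)-7-bromo-10-{[tert-butyl(dimethyl)silyl]oxy}-8-hydroxy-8-methyl-4-oxodec-2-enoate
Product: 12 prop-2-en-1-yl (2E,7S,8R)-7-bromo-10-{[tert-butyl(dimethyl)silyl]oxy}-8-methyl-4-oxo-8-[(trifluoroacetyl)oxy]dec-2-enoate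
Conditions: (CF3CO)2O, pyridine, DMAP (cat.), CH2Cl2, 0 °C
Reagents that add atoms: trifluoroacetic anhydride O=C(OC(=O)C(F)(F)F)C(F)(F)F
Why: The very reactive anhydride acylates even the hindered tertiary alcohol and turns it into a leaving group that should ionise only under Lewis acid.

**Step 8**
Reactants: 12 prop-2-en-1-yl (2E,7S,8R)-7-bromo-10-{[tert-butyl(dimethyl)silyl]oxy}-8-methyl-4-oxo-8-[(trifluoroacetyl)oxy]dec-2-enoate
Product: 14 prop-2-en-1-yl [(1S,2S,3S)-3-bromo-2-(2-{[tert-butyl(dimethyl)silyl]oxy}ethyl)-2-methyl-6-oxocyclohexyl]acetate, via silyl enol ether 13 (not isolated)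
Conditions: Et3SiH, RhCl(PPh3)3 (2 mol %), toluene, 50 °C; then Me2AlCl, CH2Cl2, −78 °C
Reagents that add atoms: none
Why: Rhodium-catalysed 1,4-hydrosilylation of the enone through its s-cis form should give the (Z)-silyl enol ether regiospecifically, and Me2AlCl then ionises the tertiary trifluoroacetate with bromine participation so that the enol ether carbon closes the six-membered ring through a chair (Lewis-acid SN1 alkylation of a silyl enol ether, Mukaiyama type), attack anti to bromine fixing the quaternary centre and the (Z)-geometry placing the acetate arm equatorial, cis to the axial methyl.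

**Step 9**
Reactants: 14 prop-2-en-1-yl [(1S,2S,3S)-3-bromo-2-(2-{[tert-butyl(dimethyl)silyl]oxy}ethyl)-2-methyl-6-oxocyclohexyl]acetate
Product: 16 prop-2-en-1-yl [(1S,2S,3S)-3-bromo-2-(2-methoxy-2-oxoethyl)-2-methyl-6-oxocyclohexyl]acetate, via carboxylic acid 15 (not isolated)
Conditions: CrO3, H2SO4, acetone–H2O, 0 °C; then Me3SiCHN2, MeOH–toluene, 0 °C
Reagents that add atoms: water O; (trimethylsilyl)diazomethane C[Si](C)(C)C=[N+]=[N-]
Why: Jones oxidation cleaves the primary silyl ether and oxidises the alcohol to the acid without enolising the hindered ketone at 0 °C, and the diazo reagent then esterifies under neutral conditions.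

**Step 10**
Reactants: 16 prop-2-en-1-yl [(1S,2S,3S)-3-bromo-2-(2-methoxy-2-oxoethyl)-2-methyl-6-oxocyclohexyl]acetate
Product: 18 prop-2-en-1-yl {(1S,2S,3S,6R)-3-bromo-2-(2-methoxy-2-oxoethyl)-2,6-dimethyl-6-[(triethylsilyl)oxy]cyclohexyl}acetate, via tertiary alkoxide 17 (not isolated)
Conditions: MeMgBr, CeCl3, THF, −78 °C; then Et3SiOTf, 2,6-lutidine, −78 to 0 °C
Reagents that add atoms: methylmagnesium bromide C[Mg]Br; triethylsilyl trifluoromethanesulfonate CC[Si](CC)(CC)OS(=O)(=O)C(F)(F)F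
Why: The organocerium reagent adds to the ketone and not to the esters, equatorial attack anti to the 1,3-related axial methyl should give the axial tertiary alkoxide, and in-situ silylation stops lactonisation onto the neighbouring ester.

**Step 11**
Reactants: 18 prop-2-en-1-yl {(1S,2S,3S,6R)-3-bromo-2-(2-methoxy-2-oxoethyl)-2,6-dimethyl-6-[(triethylsilyl)oxy]cyclohexyl}acetate
Product: 19 prop-2-en-1-yl (3aS,4S,7R,7aS)-4-bromo-3a,7-dimethyl-2-oxo-7-[(triethylsilyl)oxy]octahydro-1H-indene-1-carboxylate (C-1 epimers, largely enolised)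
Conditions: LiN(SiMe3)2 (2.2 equiv), THF, −78 to 0 °C
Reagents that add atoms: none
Why: Dieckmann condensation under kinetic control, in which the CH2 next to the tertiary ring carbon is deprotonated in preference to the neopentyl CH2 and attacks the methyl ester; the two equatorial arms should give the trans-fused hydrindanone.

**Step 12**
Reactants: 20 prop-2-yn-1-ol; 21 5-bromo-2-methylpent-2-ene
Product: 24 (2Z)-2-(4-methylpent-3-en-1-yl)-3-(trimethylsilyl)prop-2-en-1-ol, via Grignard reagent 22 (not isolated), via vinylmagnesium alkoxide 23 (not isolated)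
Conditions: 21, Mg, THF; 20, CuI (10 mol %), THF, −10 °C to rt; then Me3SiCl, 0 to 40 °C; aq. NH4Cl–HCl
Reagents that add atoms: chlorotrimethylsilane C[Si](C)(C)Cl
Why: Copper-catalysed anti-carbomagnesiation of the propargylic alkoxide places the alkyl group at C-2 and magnesium at C-3 cis to the CH2O group in a five-membered chelate, and silylation of this vinylmagnesium with retention (the O-silyl ether is cleaved on work-up) should give the (Z)-vinylsilane.

**Step 13**
Reactants: 24 (2Z)-2-(4-methylpent-3-en-1-yl)-3-(trimethylsilyl)prop-2-en-1-ol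
Product: 25 (2Z)-2-{2-[(2R)-3,3-dimethyloxiran-2-yl]ethyl}-3-(trimethylsilyl)prop-2-en-1-ol
Conditions: D-fructose-derived Shi ketone (30 mol %), KHSO5, K2CO3, Bu4NHSO4, MeCN–(MeO)2CH2–aq. buffer (pH 10.5), 0 °C
Reagents that add atoms: potassium peroxymonosulfate [K+].[O-]S(=O)(=O)OO
Why: Shi epoxidation (chiral dioxirane) is expected to select the electron-rich, unhindered terminal trisubstituted alkene over the silyl-shielded allylic alkene and to give the (R)-epoxide.

**Step 14**
Reactants: 19 prop-2-en-1-yl (3aS,4S,7R,7aS)-4-bromo-3a,7-dimethyl-2-oxo-7-[(triethylsilyl)oxy]octahydro-1H-indene-1-carboxylate; 25 (2Z)-2-{2-[(2R)-3,3-dimethyloxiran-2-yl]ethyl}-3-(trimethylsilyl)prop-2-en-1-ol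
Product: 27 prop-2-en-1-yl (3aS,4S,7R,7aS)-4-bromo-1-[4-(3,3-dimethyloxiran-2-yl)-2-methylidene-1-(trimethylsilyl)butyl]-3a,7-dimethyl-2-oxo-7-[(triethylsilyl)oxy]octahydro-1H-indene-1-carboxylate (side chain on the face of H-7a; C–Si centre and epoxide as in 28), via allyl vinyl ether 26 (not isolated)
Conditions: PPh3, i-PrO2CN=NCO2-i-Pr, toluene, 0 °C to rt; then 80–100 °C
Reagents that add atoms: none
Why: Mitsunobu O-alkylation of the enolised β-keto ester (the crowded α-carbon disfavours C-alkylation) gives the allyl vinyl ether, which on warming should undergo Claisen rearrangement through a chair on the cyclopentene face anti to the angular methyl and the axial silyloxy group, the (Z)-vinylsilane placing silicon axial and so setting the C–Si centre needed for step 19 (C-1 becomes quaternary and is reset in step 15).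

**Step 15**
Reactants: 27 (Claisen product as named in step 14)
Product: 28 (1S,3aS,4S,7R,7aS)-4-bromo-1-{(1S)-4-[(2R)-3,3-dimethyloxiran-2-yl]-2-methylidene-1-(trimethylsilyl)butyl}-3a,7-dimethyl-7-[(triethylsilyl)oxy]octahydro-2H-inden-2-one
Conditions: Pd(OAc)2 (5 mol %), PPh3, HCO2H, Et3N, THF, rt to 40 °C
Reagents that add atoms: none
Why: Palladium-catalysed deallylation with formate as hydride donor and decarboxylation of the β-keto acid give the ketone, and C-1 should equilibrate under Et3N to the epimer with the side chain anti to the angular methyl and away from the fully substituted C-7.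

**Step 16**
Reactants: 28 (ketone as named in step 15)
Product: 29 (1S,2R,3aS,4S,7R,7aS)-4-bromo-1-{(1S)-4-[(2R)-3,3-dimethyloxiran-2-yl]-2-methylidene-1-(trimethylsilyl)butyl}-3a,7-dimethyl-7-[(triethylsilyl)oxy]octahydro-1H-inden-2-ol
Conditions: LiBH(s-Bu)3, THF, −78 °C
Reagents that add atoms: none
Why: The bulky hydride should attack the cyclopentanone face anti to the large α-substituent and give the cis-2-substituted cyclopentanol.

**Step 17**
Reactants: 29 (epoxy alcohol as named in step 16)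
Product: 30 (1S,2R,3aS,4S,7R,7aS)-4-bromo-1-[(1S,5S)-5-bromo-6-hydroxy-6-methyl-2-methylidene-1-(trimethylsilyl)heptyl]-3a,7-dimethyl-7-[(triethylsilyl)oxy]octahydro-1H-inden-2-ol
Conditions: Li2NiBr4, THF, 0 °C
Reagents that add atoms: Li2NiBr4 [Li+].[Li+].[Ni+2].[Br-].[Br-].[Br-].[Br-]
Why: As in step 6, bromide opens the epoxide at the secondary carbon with inversion and sets the (S)-C–Br centre of ring A; the reagent is too weakly Lewis acidic to start an epoxide–allylsilane cyclisation.

**Step 18**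
Reactants: 30 (bromohydrin diol as named in step 17)
Product: 31 bis(trifluoroacetate) of 30 (esters at the tertiary side-chain oxygen and at O-2)
Conditions: (CF3CO)2O (excess), pyridine, DMAP (cat.), CH2Cl2, 0 °C
Reagents that add atoms: trifluoroacetic anhydride O=C(OC(=O)C(F)(F)F)C(F)(F)F
Why: Trifluoroacetylation makes the tertiary oxygen a leaving group and protects the ring hydroxyl, and the allylsilane does not react with the anhydride without a Lewis acid.

**Step 19**
Reactants: 31 bis(trifluoroacetate) of 30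
Product: 32 (1S,2R,3aS,4S,7R,7aS)-4-bromo-1-{(E)-[(4S)-4-bromo-3,3-dimethylcyclohexylidene]methyl}-3a,7-dimethyl-7-[(triethylsilyl)oxy]octahydro-1H-inden-2-yl trifluoroacetate
Conditions: Me2AlCl (3 equiv), CH2Cl2 (high dilution), −78 °C
Reagents that add atoms: none
Why: Proposed new method: Me2AlCl ionises the tertiary trifluoroacetate with anchimeric help from the vicinal bromine, so a configurationally defined bromonium/β-bromo cation forms without external electrophilic bromine (which would attack the allylsilane); the terminal CH2 of the allylsilane alkene attacks the C(CH3)2 carbon anti to bromine and the β-silyl cation loses Me3Si to give the exocyclic alkene. The closest known reaction types are Lewis-acid cation–olefin cyclisations terminated by allylsilanes (epoxide- or acetal-initiated) and enantiospecific polyene cyclisations started from bromohydrin esters. Ring A closes in the 6-endo mode (both alkene carbons end up in the ring) through a chair with bromine equatorial. No new sp3 centre is formed and the C–Br centre is carried over unchanged; the new stereo-element is the alkene geometry, controlled by the anti-SE2' rule: the (S)-bromide fixes the chair and so the face of the CH2 terminus that is attacked, the C–Si bond must lie on the opposite face, and with the (S)-configured silyl-bearing carbon this puts the hydrindane carbon cis to the ring CH2 remote from C(CH3)2, that is the (E)-alkene. The step needs ionisation of the bromo-trifluoroacetate in preference to the tertiary silyl ether and the secondary trifluoroacetate (secured by bromine participation and the better leaving group) and chair in preference to boat closure. High dilution and the proton-scavenging Lewis acid are meant to suppress intermolecular bromonium transfer and protodesilylation.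

**Step 20**
Reactants: 32 (protected target as named in step 19)
Product: 34 (1S,2R,3aS,4S,7R,7aS)-4-bromo-1-{(E)-[(4S)-4-bromo-3,3-dimethylcyclohexylidene]methyl}-3a,7-dimethyloctahydro-1H-indene-2,7-diol, via monosilyl ether 33 (not isolated)
Conditions: K2CO3, MeOH, 0 °C; then HF·pyridine, THF, 0 °C to rt
Reagents that add atoms: none
Why: Methanolysis of the labile trifluoroacetate and fluoride cleavage of the tertiary triethylsilyl ether are mild enough to leave both hindered bromides and the trisubstituted alkene untouched.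

**Compound list**

1 | tert-butyl(but-3-yn-1-yloxy)dimethylsilane | C#CCCO[Si](C)(C)C(C)(C)C | starting material
2 | [(1E)-4-{[tert-butyl(dimethyl)silyl]oxy}-2-methylbut-1-en-1-yl]dimethylalane | C/C(=C\[Al](C)C)CCO[Si](C)(C)C(C)(C)C | intermediate
3 | (2E)-5-{[tert-butyl(dimethyl)silyl]oxy}-3-methylpent-2-en-1-ol | C/C(=C\CO)CCO[Si](C)(C)C(C)(C)C | intermediate
4 | [(2R,3R)-3-(2-{[tert-butyl(dimethyl)silyl]oxy}ethyl)-3-methyloxiran-2-yl]methanol | OC[C@H]1O[C@]1(C)CCO[Si](C)(C)C(C)(C)C | intermediate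
5 | tert-butyl{2-[(2R,3S)-3-(iodomethyl)-2-methyloxiran-2-yl]ethoxy}dimethylsilane | IC[C@H]1O[C@]1(C)CCO[Si](C)(C)C(C)(C)C | intermediate
6 | dimethyl (2-oxopropyl)phosphonate | CC(=O)CP(=O)(OC)OC | starting material
7 | sodium lithium dianion of dimethyl (2-oxopropyl)phosphonate | [Na+].[Li+].[CH2-]C(=O)[CH-]P(=O)(OC)OC | intermediate
8 | dimethyl {4-[(2R,3R)-3-(2-{[tert-butyl(dimethyl)silyl]oxy}ethyl)-3-methyloxiran-2-yl]-2-oxobutyl}phosphonate | COP(=O)(OC)CC(=O)CC[C@H]1O[C@]1(C)CCO[Si](C)(C)C(C)(C)C | intermediate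
9 | prop-2-en-1-yl oxoacetate (allyl glyoxylate) | O=CC(=O)OCC=C | starting material
10 | prop-2-en-1-yl (2E)-6-[(2R,3R)-3-(2-{[tert-butyl(dimethyl)silyl]oxy}ethyl)-3-methyloxiran-2-yl]-4-oxohex-2-enoate | C=CCOC(=O)/C=C/C(=O)CC[C@H]1O[C@]1(C)CCO[Si](C)(C)C(C)(C)C | intermediate
11 | prop-2-en-1-yl (2E,7S,8R)-7-bromo-10-{[tert-butyl(dimethyl)silyl]oxy}-8-hydroxy-8-methyl-4-oxodec-2-enoate | C=CCOC(=O)/C=C/C(=O)CC[C@H](Br)[C@](C)(O)CCO[Si](C)(C)C(C)(C)C | intermediate
12 | prop-2-en-1-yl (2E,7S,8R)-7-bromo-10-{[tert-butyl(dimethyl)silyl]oxy}-8-methyl-4-oxo-8-[(trifluoroacetyl)oxy]dec-2-enoate | C=CCOC(=O)/C=C/C(=O)CC[C@H](Br)[C@](C)(OC(=O)C(F)(F)F)CCO[Si](C)(C)C(C)(C)C | intermediate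
13 | prop-2-en-1-yl (3Z,7S,8R)-7-bromo-10-{[tert-butyl(dimethyl)silyl]oxy}-8-methyl-4-[(triethylsilyl)oxy]-8-[(trifluoroacetyl)oxy]dec-3-enoate | C=CCOC(=O)C/C=C(\O[Si](CC)(CC)CC)CC[C@H](Br)[C@](C)(OC(=O)C(F)(F)F)CCO[Si](C)(C)C(C)(C)C | intermediate
14 | prop-2-en-1-yl [(1S,2S,3S)-3-bromo-2-(2-{[tert-butyl(dimethyl)silyl]oxy}ethyl)-2-methyl-6-oxocyclohexyl]acetate | C=CCOC(=O)C[C@@H]1C(=O)CC[C@H](Br)[C@@]1(C)CCO[Si](C)(C)C(C)(C)C | intermediate
15 | {(1S,2S,6S)-2-bromo-1-methyl-5-oxo-6-[2-oxo-2-(prop-2-en-1-yloxy)ethyl]cyclohexyl}acetic acid | C=CCOC(=O)C[C@@H]1C(=O)CC[C@H](Br)[C@@]1(C)CC(=O)O | intermediate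
16 | prop-2-en-1-yl [(1S,2S,3S)-3-bromo-2-(2-methoxy-2-oxoethyl)-2-methyl-6-oxocyclohexyl]acetate | C=CCOC(=O)C[C@@H]1C(=O)CC[C@H](Br)[C@@]1(C)CC(=O)OC | intermediate
17 | prop-2-en-1-yl [(1S,2S,3S,6R)-3-bromo-6-hydroxy-2-(2-methoxy-2-oxoethyl)-2,6-dimethylcyclohexyl]acetate (formed as its bromomagnesium alkoxide) | C=CCOC(=O)C[C@@H]1[C@](C)(O)CC[C@H](Br)[C@@]1(C)CC(=O)OC | intermediate
18 | prop-2-en-1-yl {(1S,2S,3S,6R)-3-bromo-2-(2-methoxy-2-oxoethyl)-2,6-dimethyl-6-[(triethylsilyl)oxy]cyclohexyl}acetate | C=CCOC(=O)C[C@@H]1[C@](C)(O[Si](CC)(CC)CC)CC[C@H](Br)[C@@]1(C)CC(=O)OC | intermediate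
19 | prop-2-en-1-yl (3aS,4S,7R,7aS)-4-bromo-3a,7-dimethyl-2-oxo-7-[(triethylsilyl)oxy]octahydro-1H-indene-1-carboxylate (C-1 epimers/enol) | C=CCOC(=O)C1C(=O)C[C@]2(C)[C@@H](Br)CC[C@@](C)(O[Si](CC)(CC)CC)[C@@H]12 | intermediate
20 | prop-2-yn-1-ol | C#CCO | starting material
21 | 5-bromo-2-methylpent-2-ene | CC(C)=CCCBr | starting material
22 | (4-methylpent-3-en-1-yl)magnesium bromide | CC(C)=CCC[Mg]Br | intermediate
23 | bromomagnesium (2Z)-3-(bromomagnesio)-2-(4-methylpent-3-en-1-yl)prop-2-en-1-olate | Br[Mg]OC/C(=C\[Mg]Br)CCC=C(C)C | intermediate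
24 | (2Z)-2-(4-methylpent-3-en-1-yl)-3-(trimethylsilyl)prop-2-en-1-ol | OC/C(=C\[Si](C)(C)C)CCC=C(C)C | intermediate
25 | (2Z)-2-{2-[(2R)-3,3-dimethyloxiran-2-yl]ethyl}-3-(trimethylsilyl)prop-2-en-1-ol | OC/C(=C\[Si](C)(C)C)CC[C@H]1OC1(C)C | intermediate
26 | prop-2-en-1-yl (3aS,4S,7R,7aS)-4-bromo-2-{[(2Z)-2-{2-[(2R)-3,3-dimethyloxiran-2-yl]ethyl}-3-(trimethylsilyl)prop-2-en-1-yl]oxy}-3a,7-dimethyl-7-[(triethylsilyl)oxy]-3a,4,5,6,7,7a-hexahydro-3H-indene-1-carboxylate | C=CCOC(=O)C1=C(OC/C(=C\[Si](C)(C)C)CC[C@H]3OC3(C)C)C[C@]2(C)[C@@H](Br)CC[C@@](C)(O[Si](CC)(CC)CC)[C@@H]12 | intermediate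
27 | prop-2-en-1-yl (3aS,4S,7R,7aS)-4-bromo-1-[4-(3,3-dimethyloxiran-2-yl)-2-methylidene-1-(trimethylsilyl)butyl]-3a,7-dimethyl-2-oxo-7-[(triethylsilyl)oxy]octahydro-1H-indene-1-carboxylate (side chain cis to H-7a; C–Si centre and epoxide as in 28) | C=CCOC(=O)[C@@]1([C@H]([Si](C)(C)C)C(=C)CC[C@H]3OC3(C)C)C(=O)C[C@]2(C)[C@@H](Br)CC[C@@](C)(O[Si](CC)(CC)CC)[C@@H]12 | intermediate
28 | (1S,3aS,4S,7R,7aS)-4-bromo-1-{(1S)-4-[(2R)-3,3-dimethyloxiran-2-yl]-2-methylidene-1-(trimethylsilyl)butyl}-3a,7-dimethyl-7-[(triethylsilyl)oxy]octahydro-2H-inden-2-one | C=C(CC[C@H]1OC1(C)C)[C@@H]([Si](C)(C)C)[C@@H]2C(=O)C[C@]3(C)[C@@H](Br)CC[C@@](C)(O[Si](CC)(CC)CC)[C@@H]23 | intermediate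
29 | (1S,2R,3aS,4S,7R,7aS)-4-bromo-1-{(1S)-4-[(2R)-3,3-dimethyloxiran-2-yl]-2-methylidene-1-(trimethylsilyl)butyl}-3a,7-dimethyl-7-[(triethylsilyl)oxy]octahydro-1H-inden-2-ol | C=C(CC[C@H]1OC1(C)C)[C@@H]([Si](C)(C)C)[C@@H]2[C@H](O)C[C@]3(C)[C@@H](Br)CC[C@@](C)(O[Si](CC)(CC)CC)[C@@H]23 | intermediate
30 | (1S,2R,3aS,4S,7R,7aS)-4-bromo-1-[(1S,5S)-5-bromo-6-hydroxy-6-methyl-2-methylidene-1-(trimethylsilyl)heptyl]-3a,7-dimethyl-7-[(triethylsilyl)oxy]octahydro-1H-inden-2-ol | CC(C)(O)[C@@H](Br)CCC(=C)[C@@H]([Si](C)(C)C)[C@@H]2[C@H](O)C[C@]3(C)[C@@H](Br)CC[C@@](C)(O[Si](CC)(CC)CC)[C@@H]23 | intermediate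
31 | bis(trifluoroacetate) of 30 (tertiary side-chain ester and 2-O-ester) | CC(C)(OC(=O)C(F)(F)F)[C@@H](Br)CCC(=C)[C@@H]([Si](C)(C)C)[C@@H]2[C@H](OC(=O)C(F)(F)F)C[C@]3(C)[C@@H](Br)CC[C@@](C)(O[Si](CC)(CC)CC)[C@@H]23 | intermediate
32 | (1S,2R,3aS,4S,7R,7aS)-4-bromo-1-{(E)-[(4S)-4-bromo-3,3-dimethylcyclohexylidene]methyl}-3a,7-dimethyl-7-[(triethylsilyl)oxy]octahydro-1H-inden-2-yl trifluoroacetate | CC1(C)C/C(=C/[C@@H]2[C@H](OC(=O)C(F)(F)F)C[C@]3(C)[C@@H](Br)CC[C@@](C)(O[Si](CC)(CC)CC)[C@@H]23)CC[C@@H]1Br | intermediate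
33 | (1S,2R,3aS,4S,7R,7aS)-4-bromo-1-{(E)-[(4S)-4-bromo-3,3-dimethylcyclohexylidene]methyl}-3a,7-dimethyl-7-[(triethylsilyl)oxy]octahydro-1H-inden-2-ol | CC1(C)C/C(=C/[C@@H]2[C@H](O)C[C@]3(C)[C@@H](Br)CC[C@@](C)(O[Si](CC)(CC)CC)[C@@H]23)CC[C@@H]1Br | intermediate
34 | (1S,2R,3aS,4S,7R,7aS)-4-bromo-1-{(E)-[(4S)-4-bromo-3,3-dimethylcyclohexylidene]methyl}-3a,7-dimethyloctahydro-1H-indene-2,7-diol | CC1(C)C/C(=C/[C@@H]2[C@H](O)C[C@]3(C)[C@@H](Br)CC[C@@](C)(O)[C@@H]23)CC[C@@H]1Br | target

**Count and risks**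

Total step count: 20. Longest linear sequence: 18 steps (steps 1–11, then 14–20); steps 12–13 make the side-chain fragment.

Steps most likely to fail:

1. Step 19 (Proposed new method). What may go wrong: ionisation followed by elimination or intermolecular bromonium transfer instead of ring closure; protodesilylation of the allylsilane; closure through a boat or a syn-SE2' pathway, which would give the (Z)-alkene. Fallback (sets out from 21 and 19, returns at 32): the same bond is made by the well-known Lewis-acid epoxide-initiated cyclisation onto an allylsilane, and bromine is put in afterwards. An epoxide-derived chair attacks the opposite face of the CH2 terminus, so the epimeric silane is needed. Grignard reagent 22 (from 21) is added under CuI catalysis to 3-(trimethylsilyl)prop-2-yn-1-ol and protonated to give (2E)-2-(4-methylpent-3-en-1-yl)-3-(trimethylsilyl)prop-2-en-1-ol F1. Shi epoxidation gives the (R)-epoxide F2. Mitsunobu O-alkylation and Claisen rearrangement with 19 give the C–Si epimer of 27, F3 (silicon now equatorial in the chair). Palladium-catalysed deallylative decarboxylation gives ketone F4, LiBH(s-Bu)3 gives alcohol F5, and trifluoroacetylation of O-2 gives F6. Et2AlCl (or BF3·OEt2) should then close ring A to the (E)-alkene with the (R)-configured ring-A alcohol F7. Appel bromination (CBr4, PPh3), or triflate formation and LiBr, displaces the hydroxyl with inversion and gives 32. The weak point is this SN2 displacement at a neopentyl-type secondary carbon.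

2. Step 8. What may go wrong: incomplete (Z)-selectivity in the hydrosilylation (gives the epimer at the acetate-bearing ring carbon); E1 loss of a proton from the tertiary cation; hydrolysis of the enol ether before closure. Fallback (sets out from 5, returns at 14): the enol is activated as a β-keto ester instead. The dianion of methyl acetoacetate is alkylated with 5 to give methyl 5-[(2R,3R)-3-(2-{[tert-butyl(dimethyl)silyl]oxy}ethyl)-3-methyloxiran-2-yl]-3-oxopentanoate F8. Li2NiBr4 gives bromohydrin F9 and trifluoroacetic anhydride gives trifluoroacetate F10. SnCl4 closes the ring through the chelated enol to the bromocyclohexanone β-keto ester F11. C-Alkylation with allyl bromoacetate (NaH, DMF) gives the quaternary keto diester F12, and Krapcho demethoxycarbonylation (LiCl, wet DMSO, 140 °C) gives 14. Its epimer at the acetate-bearing carbon is expected alongside and has to be separated and re-equilibrated.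

3. Step 14. What may go wrong: C-alkylation instead of O-alkylation in the Mitsunobu stage; loss of the chair or facial preference in the rearrangement, which gives the epimeric C–Si centre. Fallback (sets out from 19, returns at 26 and so at 27): the polarity of the ether formation is reversed. 19 is converted (NaH, PhN(SO2CF3)2) into the enol triflate, prop-2-en-1-yl (3aS,4S,7R,7aS)-4-bromo-3a,7-dimethyl-7-[(triethylsilyl)oxy]-2-{[(trifluoromethyl)sulfonyl]oxy}-3a,4,5,6,7,7a-hexahydro-3H-indene-1-carboxylate F13. Addition–elimination of the sodium alkoxide of 25 gives 26 free of C-alkylated material, and heating gives 27. Any epimer at the C–Si centre is the compound F3 and can be carried through the fallback for step 19.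

**Further compounds**

F1 | step 19 | (2E)-2-(4-methylpent-3-en-1-yl)-3-(trimethylsilyl)prop-2-en-1-ol | OC/C(=C/[Si](C)(C)C)CCC=C(C)C
F2 | step 19 | (2E)-2-{2-[(2R)-3,3-dimethyloxiran-2-yl]ethyl}-3-(trimethylsilyl)prop-2-en-1-ol | OC/C(=C/[Si](C)(C)C)CC[C@H]1OC1(C)C
F3 | step 19 | epimer of 27 at the silyl-bearing carbon | C=CCOC(=O)[C@@]1([C@@H]([Si](C)(C)C)C(=C)CC[C@H]3OC3(C)C)C(=O)C[C@]2(C)[C@@H](Br)CC[C@@](C)(O[Si](CC)(CC)CC)[C@@H]12
F4 | step 19 | epimer of 28 at the silyl-bearing carbon | C=C(CC[C@H]1OC1(C)C)[C@H]([Si](C)(C)C)[C@@H]2C(=O)C[C@]3(C)[C@@H](Br)CC[C@@](C)(O[Si](CC)(CC)CC)[C@@H]23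
F5 | step 19 | epimer of 29 at the silyl-bearing carbon | C=C(CC[C@H]1OC1(C)C)[C@H]([Si](C)(C)C)[C@@H]2[C@H](O)C[C@]3(C)[C@@H](Br)CC[C@@](C)(O[Si](CC)(CC)CC)[C@@H]23
F6 | step 19 | 2-O-trifluoroacetate of F5 | C=C(CC[C@H]1OC1(C)C)[C@H]([Si](C)(C)C)[C@@H]2[C@H](OC(=O)C(F)(F)F)C[C@]3(C)[C@@H](Br)CC[C@@](C)(O[Si](CC)(CC)CC)[C@@H]23
F7 | step 19 | (1S,2R,3aS,4S,7R,7aS)-4-bromo-1-{(E)-[(4R)-4-hydroxy-3,3-dimethylcyclohexylidene]methyl}-3a,7-dimethyl-7-[(triethylsilyl)oxy]octahydro-1H-inden-2-yl trifluoroacetate | CC1(C)C/C(=C/[C@@H]2[C@H](OC(=O)C(F)(F)F)C[C@]3(C)[C@@H](Br)CC[C@@](C)(O[Si](CC)(CC)CC)[C@@H]23)CC[C@H]1O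
F8 | step 8 | methyl 5-[(2R,3R)-3-(2-{[tert-butyl(dimethyl)silyl]oxy}ethyl)-3-methyloxiran-2-yl]-3-oxopentanoate | COC(=O)CC(=O)CC[C@H]1O[C@]1(C)CCO[Si](C)(C)C(C)(C)C
F9 | step 8 | methyl (6S,7R)-6-bromo-9-{[tert-butyl(dimethyl)silyl]oxy}-7-hydroxy-7-methyl-3-oxononanoate | COC(=O)CC(=O)CC[C@H](Br)[C@](C)(O)CCO[Si](C)(C)C(C)(C)C
F10 | step 8 | methyl (6S,7R)-6-bromo-9-{[tert-butyl(dimethyl)silyl]oxy}-7-methyl-3-oxo-7-[(trifluoroacetyl)oxy]nonanoate | COC(=O)CC(=O)CC[C@H](Br)[C@](C)(OC(=O)C(F)(F)F)CCO[Si](C)(C)C(C)(C)C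
F11 | step 8 | methyl (2S,3S)-3-bromo-2-(2-{[tert-butyl(dimethyl)silyl]oxy}ethyl)-2-methyl-6-oxocyclohexane-1-carboxylate (C-1 epimers/enol) | COC(=O)C1C(=O)CC[C@H](Br)[C@@]1(C)CCO[Si](C)(C)C(C)(C)C
F12 | step 8 | methyl (2S,3S)-3-bromo-2-(2-{[tert-butyl(dimethyl)silyl]oxy}ethyl)-2-methyl-6-oxo-1-[2-oxo-2-(prop-2-en-1-yloxy)ethyl]cyclohexane-1-carboxylate (C-1 epimers) | COC(=O)C1(CC(=O)OCC=C)C(=O)CC[C@H](Br)[C@@]1(C)CCO[Si](C)(C)C(C)(C)C
F13 | step 14 | prop-2-en-1-yl (3aS,4S,7R,7aS)-4-bromo-3a,7-dimethyl-7-[(triethylsilyl)oxy]-2-{[(trifluoromethyl)sulfonyl]oxy}-3a,4,5,6,7,7a-hexahydro-3H-indene-1-carboxylate | C=CCOC(=O)C1=C(OS(=O)(=O)C(F)(F)F)C[C@]2(C)[C@@H](Br)CC[C@@](C)(O[Si](CC)(CC)CC)[C@@H]12
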